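**Numbering used throughout.** Ring A: C1 (isobutyryl, prenyl), C2 (enone carbonyl), C3, C4 (carries the ring oxygen O4), C5 (methyl, prenyl), C6 (ketone). Ring B: O4–C8–C7–C3. C9 is the exocyclic carbinol. Oxygens take the number of their carbon.

## The problem

The target 21 is a dearomatised, fully C-alkylated acylphloroglucinol: a six-membered carbocycle (ring A) fused along C3–C4 to a 2,3-dihydrofuran (ring B). It has four stereocentres: the quaternary carbons C1 (R) and C5 (S), 1,3-related across C6 with their prenyl groups trans, and the vicinal pair C8 (S) and C9 (S). C8 and C9 can be set together from one precursor, but they are too far away to direct C5 or C1. C5 can offer C1 no more than the difference between a methyl and a prenyl group, so ring A needs absolute control of its own. Three trisubstituted alkenes exclude hydrogenation, electrophilic oxidants and strong protic or Lewis acids, which would also cyclise a prenyl group onto a neighbouring enol or carboxyl oxygen. Once C1 is quaternary the molecule is a non-enolisable β-triketone that nucleophiles cleave by retro-Claisen reaction. Ring B must be closed by O4 and not O2, and as a five- and not a six-membered ether. The enabling feature is that ring A is a 2-acylcyclohexane-1,3,5-trione whose C5 is a fully substituted malonyl carbon between C4 and C6. The ring therefore divides into a methylmalonyl unit (C4–C5–C6) and an acylated β-diketone (C3–C2–C1). Because C5 is quaternary the ring cannot aromatise or enolise there, and the acyl group on C1 keeps C4 and C6 different, so a malonate stereocentre survives the ring synthesis.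

## Retrosynthesis

**21 ⇒ 18 + 20 (C1–prenyl bond).** The C1 prenyl group is removed first. In 18, C1 is the only remaining carbon acid, whereas at any earlier stage C3 would be alkylated in preference. Quaternising C1 also creates the base-labile triketone, which is best done last. The forward step must prenylate carbon rather than oxygen, at the unsubstituted allyl terminus, anti to the C5 prenyl group and under non-nucleophilic conditions. A palladium allylation with the carbonate 20 (from prenol 19) meets the first, second and fourth demands; the facial demand is the weak point and is given a chiral ligand.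

**18 ⇒ 12 + 15 (C3–C7 and O4–C8, ring B).** Both bonds are traced to one epoxy aldehyde 15 that carries C7 as the carbonyl carbon and C8/C9 as a preformed epoxide. Reductive alkylation of the C3–H acid 12 gives the epoxide 17 by way of the alkylidene 16, and 5-exo opening by O4 inverts C8 and leaves C9 untouched. The neighbouring cut, C3-alkylation with an allylic halide and later epoxidation, fails because the product would hold three trisubstituted alkenes of equal reactivity. The forward reaction needs hydride transfer to 16 to outrun any attack on the epoxide, and closure through O4 at C8. The free C4 enol against the chelated C2 enol, and base instead of acid, are the handles.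

**15 ⇒ 14 ⇒ 13.** The aldehyde comes from the epoxy alcohol 14 by oxidation, and 14 from nerol 13 by Sharpless epoxidation. The Z-alkene and the D-tartrate together give the (2R,3S)-epoxide that becomes (8S,9S) after inversion at C8. Any minor enantiomer of 15 ends as a diastereomer of 18 and can be removed there, since C5 is already fixed.

**12 ⇒ 8 + 9 (C3–C4 and C1–C6, ring A; key step).** Ring A is opened into the acyl imidazole 8 and 5-methylhexane-2,4-dione 9, used as its dianion 10. The terminal carbon of 10 becomes C3 and attacks the imidazolide carbonyl (C4). The central carbon becomes C1 and closes on the ester (C6) through the open-chain triketo ester 11. Against its neighbours: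
- Dearomatising an acylphloroglucinol would need an enantioselective C5 alkylation of a flat ring.
- Building the ring without the acyl group would pass through a 4,4-disubstituted trione that has a mirror plane through C5, so the stereocentre would be lost.

Here the isobutyryl group arrives with 9, and the order of the two acyl transfers alone decides which malonyl carbonyl becomes C4.

**8 ⇒ 7 ⇒ 5 ⇒ 3 + 4.** The imidazolide comes from the half-acid 7, and 7 from the mixed diester 5 by selective loss of the tert-butyl group. In 5 the quaternary centre is made by enantioselective phase-transfer prenylation of the α-methylmalonate 3 with prenyl bromide 4. Enzymatic desymmetrisation of a symmetrical diester with pig liver esterase would be two steps shorter. For α-methylmalonates, however, the sense and size of its selectivity change with the length of the second chain, and a five-carbon chain lies in the crossover region. The ammonium catalyst is available in both mirror-image forms and the two esters of 5 can be told apart chemically. The tert-butyl ester must be removed without protic acid, because the prenyl alkene would lactonise onto the new carboxyl group.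

**3 ⇒ 2 ⇒ 1.** The mixed malonate 3 is assembled by esterifying the half-ester 2, which comes from alcoholysis of methyl Meldrum's acid 1.

## Roads not taken

**Alternative 1:** Here C3–C7 and O4–C8 are cut on an aromatic ring. An ortho-iodophenol adds oxidatively to zerovalent palladium, the vinyl end of a branched C5 diene inserts, and the phenoxide attacks the allyl–palladium at C8 under a chiral ligand. This gives the 2-isopropenyl-2,3-dihydrobenzofuran A1.
- Merits: robust aromatic intermediates, catalyst control of C8, and an unambiguous ring oxygen, since only one phenol is free. In that respect it is better than the chosen plan, which has to earn O4 selectivity from the acyl chelate.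
- Weak points: the isopropenyl group of A1 must still be turned into the C9 carbinol with its homoprenyl chain and a second stereocentre. Ring A must then be acylated and dearomatised twice, creating C5 and C1 with no stereocontrol beyond the distant C8. The methoxymethyl ethers need acid in the presence of prenyl groups.
- Comparison: the chosen plan sets C5 absolutely before the ring exists and reaches the same stage in fewer operations.

**Alternative 2:** The cut is C2–C3. A dioxinone loses acetone on heating and the acylketene carbon (C2) is attacked by the enol ether carbon C3 of a preformed dihydrofuran. This closes ring A to the vinylogous ester dione A2, with C5, C8, C9 and ring B already in place.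
- Merits: neutral thermal conditions and complete regiochemical certainty for ring B, an advantage over the chosen plan.
- Weak points: the precursor needs the C5 quaternary stereocentre built next to an acid-sensitive cyclic enol ether, in a long linear sequence. Acylketenes normally add to enol ethers by [4+2] cycloaddition to pyranones, not by C-acylation. A2 still lacks both C1 substituents, so a C-acylation and the same unresolved C1 prenylation follow.
- Comparison: the chosen plan brings the acyl group in with the diketone and has one fewer bond to make at C1.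

**Alternative 3:** The cut is C7–C8. An aryl carbene generated at C7 from an aldehyde tosylhydrazone inserts into the ether C8–H bond, giving the silyl-protected dihydrobenzofuran A3 with the complete side chain.
- Merits: C9 can come from a simple chiral tertiary alcohol, the ring oxygen is again unambiguous, and ring B forms in one C–H functionalisation.
- Weak points: donor carbenes without an acceptor group tend to give azines and to cyclopropanate trisubstituted alkenes. Control of C8 by the adjacent quaternary C9 is uncertain. As with A1, both ring A quaternary centres remain to be made on an aromatic ring without control.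
- Comparison: the chosen plan has the more delicate ring B closure but solves the harder problem, C5, at the outset.

Key step: step 6

Assumption 1: in step 3 the (R,R)-ammonium salt is taken to deliver (R)-5; should prenyl bromide respond with the opposite sense, the mirror-image salt is used and nothing else changes.
Assumption 2: in step 11 one enantiomer of the ligand is taken to favour the enolate face anti to the C5 prenyl group; that enantiomer is the one used.

## Route

Step 1
Reactants: 1 2,2,5-trimethyl-1,3-dioxane-4,6-dione (methyl Meldrum's acid)
Product: 2 3-tert-butoxy-2-methyl-3-oxopropanoic acid (racemic)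
Conditions: t-BuOH, reflux
Reagents that add atoms: tert-butanol, CC(C)(C)O
Why: Alcoholysis of the Meldrum's acid ring with loss of acetone gives the malonic half-ester directly; the temperature stays below that of decarboxylation.

Step 2
Reactants: 2 3-tert-butoxy-2-methyl-3-oxopropanoic acid
Product: 3 tert-butyl 2,2-diphenylethyl 2-methylpropanedioate (racemic, configurationally labile)
Conditions: 2,2-diphenylethanol, DCC, DMAP (cat.), CH2Cl2, 0 °C to rt
Reagents that add atoms: 2,2-diphenylethanol, OCC(c1ccccc1)c1ccccc1
Why: Steglich esterification; it gives the malonate with two clearly different ester groups that the phase-transfer alkylation needs.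

Step 3
Reactants: 3 tert-butyl 2,2-diphenylethyl 2-methylpropanedioate; 4 1-bromo-3-methylbut-2-ene (prenyl bromide)
Product: 5 1-tert-butyl 3-(2,2-diphenylethyl) (2R)-2-methyl-2-(3-methylbut-2-en-1-yl)propanedioate
Conditions: (11bR,11'bR)-2,6-bis(3,4,5-trifluorophenyl)-3,3',5,5'-tetrahydro-4,4'-spirobi[dinaphtho[2,1-c:1',2'-e]azepin]-4-ium bromide (5 mol%), 50% aq KOH, toluene, −40 °C
Reagents that add atoms: none
Why: Enantioselective phase-transfer alkylation of an α-methylmalonate with an allylic bromide; the chiral ammonium cation pairs with the enolate and shields one face, the two unlike esters making the faces distinguishable. The future C5 stereocentre is set here by the catalyst.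

Step 4
Reactants: 5 1-tert-butyl 3-(2,2-diphenylethyl) (2R)-2-methyl-2-(3-methylbut-2-en-1-yl)propanedioate
Product: 7 (2S)-2-[(2,2-diphenylethoxy)carbonyl]-2,5-dimethylhex-4-enoic acid, via trimethylsilyl ester 6 (not isolated)
Conditions: Me3SiOTf, 2,6-lutidine, CH2Cl2, 0 °C to rt; then pH 4 buffer
Reagents that add atoms: none
Why: Silyl-triflate cleavage of a tert-butyl ester (loss of 2-methylpropene to the silyl ester, hydrolysed on work-up) under buffered aprotic conditions, chosen because protic acid would lactonise the prenyl alkene onto the new carboxyl group. The primary ester is untouched and the quaternary centre cannot epimerise.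

Step 5
Reactants: 7 (2S)-2-[(2,2-diphenylethoxy)carbonyl]-2,5-dimethylhex-4-enoic acid
Product: 8 2,2-diphenylethyl (2S)-2-(1H-imidazole-1-carbonyl)-2,5-dimethylhex-4-enoate
Conditions: CDI (1.1 equiv), THF, rt; cold aqueous wash to remove imidazole
Reagents that add atoms: 1,1'-carbonyldiimidazole, O=C(n1ccnc1)n1ccnc1
Why: Standard acyl imidazole formation; with no α-hydrogen neither ketene formation nor racemisation is possible, and the hindered imidazolide is isolable.

Step 6
Reactants: 8 2,2-diphenylethyl (2S)-2-(1H-imidazole-1-carbonyl)-2,5-dimethylhex-4-enoate; 9 5-methylhexane-2,4-dione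
Product: 12 (6S)-3,5-dihydroxy-6-methyl-6-(3-methylbut-2-en-1-yl)-2-(2-methylpropanoyl)cyclohexa-2,4-dien-1-one, via dilithium dianion 10 (not isolated), via open-chain triketo ester 11 (not isolated)
Conditions: 9 (2.2 equiv), LiN(iPr)2 (4.4 equiv), THF, −78 to 0 °C; then 8, −78 °C to rt, then 50 °C; 1 M HCl, 0 °C
Reagents that add atoms: none
Why: LiN(iPr)2 converts 9 into dianion 10, deprotonated at the methyl group and not at the isopropyl methine, and its terminal carbanion attacks the imidazolide carbonyl of 8 to form C3–C4; the second equivalent of 10 takes up the acidic protons of the resulting triketo ester 11. On warming, the C1 enolate of 11 attacks the ester carbonyl in a 6-exo-trig Claisen (Dieckmann-type) closure that forms C1–C6 and ring A and expels 2,2-diphenylethoxide. The closest known chemistry is the terminal acylation of β-diketone dianions and the base-mediated Claisen cyclisation of 3,5,7-triketo esters to acylphloroglucinols, here stopped at the non-aromatic stage as in syncarpic-acid-type triones. No stereocentre is created: the C5 configuration is fixed by the order of acyl transfer, imidazolide first and ester second. That order is secured by the large reactivity gap between an acyl imidazole and a hindered alkyl ester and by the terminal carbon being the most nucleophilic site of 10. O-acylation to a six-membered lactone is reversible under the alkoxide present, whereas the doubly stabilised acyl-triketonate is the thermodynamic sink. Because C5 is quaternary there is no enolisation, no ketene pathway and no aromatisation, and because the isobutyryl group stays on C1 the carbonyls C4 and C6 remain distinct.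

Step 7
Reactants: 13 nerol, (2Z)-3,7-dimethylocta-2,6-dien-1-ol
Product: 14 [(2R,3S)-3-methyl-3-(4-methylpent-3-en-1-yl)oxiran-2-yl]methanol
Conditions: Ti(OiPr)4 (10 mol%), D-(−)-diethyl tartrate (12 mol%), t-BuOOH, 4 Å molecular sieves, CH2Cl2, −20 °C
Reagents that add atoms: tert-butyl hydroperoxide, CC(C)(C)OO
Why: Sharpless asymmetric epoxidation; the titanium–D-tartrate complex delivers oxygen only to the allylic alkene and to the face that gives the (2R,3S)-epoxide of the Z-alcohol. This sets C9 and, before inversion, C8.

Step 8
Reactants: 14 [(2R,3S)-3-methyl-3-(4-methylpent-3-en-1-yl)oxiran-2-yl]methanol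
Product: 15 (2S,3S)-3-methyl-3-(4-methylpent-3-en-1-yl)oxirane-2-carbaldehyde
Conditions: TEMPO (10 mol%), PhI(OAc)2 (1.1 equiv), CH2Cl2, rt; used at once
Reagents that add atoms: none
Why: Oxoammonium oxidation of a primary alcohol under non-basic conditions that leave the epoxide and its α-stereocentre intact; the change of descriptor at C2 is formal only.

Step 9
Reactants: 12 (6S)-3,5-dihydroxy-6-methyl-6-(3-methylbut-2-en-1-yl)-2-(2-methylpropanoyl)cyclohexa-2,4-dien-1-one; 15 (2S,3S)-3-methyl-3-(4-methylpent-3-en-1-yl)oxirane-2-carbaldehyde
Product: 18 (2S,7S)-4-hydroxy-2-[(2S)-2-hydroxy-6-methylhept-5-en-2-yl]-7-methyl-7-(3-methylbut-2-en-1-yl)-5-(2-methylpropanoyl)-2,3-dihydro-1-benzofuran-6(7H)-one, via C3 alkylidene 16 (not isolated), via C3 epoxymethyl triketone 17 (not isolated)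
Conditions: 15 (1.2 equiv), L-proline (20 mol%), diethyl 2,6-dimethyl-1,4-dihydropyridine-3,5-dicarboxylate (1.2 equiv), CH2Cl2, 0 °C to rt; then Et3N (1.0 equiv), MeOH, 40 °C
Reagents that add atoms: none
Why: Three-component reductive alkylation of a cyclic 1,3-dicarbonyl C–H acid: amine-catalysed Knoevenagel condensation at C3 gives 16, which the dihydropyridine reduces at once to 17. One equivalent of base then lets the O4 enolate open the epoxide at C8 in a 5-exo-tet SN2 step, while O2 stays locked in the hydrogen-bonded acyl chelate. C8 is inverted (R to S), C9 keeps its configuration, and no stereocentre is made from a prochiral atom.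

Step 10
Reactants: 19 3-methylbut-2-en-1-ol (prenol)
Product: 20 tert-butyl 3-methylbut-2-en-1-yl carbonate
Conditions: Boc2O, n-Bu4NHSO4 (cat.), 30% aq NaOH, CH2Cl2, 0 °C to rt
Reagents that add atoms: di-tert-butyl dicarbonate, CC(C)(C)OC(=O)OC(=O)OC(C)(C)C
Why: Routine alkoxycarbonylation of a primary allylic alcohol under phase-transfer conditions.

Step 11
Reactants: 18 (2S,7S)-4-hydroxy-2-[(2S)-2-hydroxy-6-methylhept-5-en-2-yl]-7-methyl-7-(3-methylbut-2-en-1-yl)-5-(2-methylpropanoyl)-2,3-dihydro-1-benzofuran-6(7H)-one; 20 tert-butyl 3-methylbut-2-en-1-yl carbonate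
Product: 21 (2S,5R,7S)-2-[(2S)-2-hydroxy-6-methylhept-5-en-2-yl]-7-methyl-5,7-bis(3-methylbut-2-en-1-yl)-5-(2-methylpropanoyl)-2,3-dihydro-1-benzofuran-4,6(5H,7H)-dione
Conditions: Pd2(dba)3·CHCl3 (2.5 mol%), trans-N,N'-bis[2-(diphenylphosphanyl)benzoyl]cyclohexane-1,2-diamine (7.5 mol%; the matched enantiomer), 20 (1.5 equiv), CH2Cl2, 0 °C to rt
Reagents that add atoms: none
Why: Tsuji–Trost allylic alkylation: zerovalent palladium ionises 20 to a prenyl–palladium cation, CO2 and tert-butoxide, which deprotonates the acidic C1–H, so no external base or nucleophile meets the product. The soft tricarbonyl carbanion attacks the unsubstituted allyl terminus, and O-prenyl products re-ionise and drain to the C-prenyl compound. C1 is set by attack anti to the C5 prenyl group; this substrate bias is modest, the chiral ligand pocket is meant to reinforce it, and the C1 epimer would be a separable diastereomer.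

## Compound list

1 | 2,2,5-trimethyl-1,3-dioxane-4,6-dione | CC1C(=O)OC(C)(C)OC1=O | starting material
2 | 3-tert-butoxy-2-methyl-3-oxopropanoic acid (racemic) | CC(C(=O)O)C(=O)OC(C)(C)C | intermediate
3 | tert-butyl 2,2-diphenylethyl 2-methylpropanedioate (racemic) | CC(C(=O)OCC(c1ccccc1)c1ccccc1)C(=O)OC(C)(C)C | intermediate
4 | 1-bromo-3-methylbut-2-ene (prenyl bromide) | CC(C)=CCBr | starting material
5 | 1-tert-butyl 3-(2,2-diphenylethyl) (2R)-2-methyl-2-(3-methylbut-2-en-1-yl)propanedioate | CC(C)(C)OC(=O)[C@](C)(CC=C(C)C)C(=O)OCC(c1ccccc1)c1ccccc1 | intermediate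
6 | 2,2-diphenylethyl trimethylsilyl (2R)-2-methyl-2-(3-methylbut-2-en-1-yl)propanedioate | C[Si](C)(C)OC(=O)[C@](C)(CC=C(C)C)C(=O)OCC(c1ccccc1)c1ccccc1 | intermediate (not isolated)
7 | (2S)-2-[(2,2-diphenylethoxy)carbonyl]-2,5-dimethylhex-4-enoic acid | OC(=O)[C@](C)(CC=C(C)C)C(=O)OCC(c1ccccc1)c1ccccc1 | intermediate
8 | 2,2-diphenylethyl (2S)-2-(1H-imidazole-1-carbonyl)-2,5-dimethylhex-4-enoate | O=C(n1ccnc1)[C@](C)(CC=C(C)C)C(=O)OCC(c1ccccc1)c1ccccc1 | intermediate
9 | 5-methylhexane-2,4-dione | CC(=O)CC(=O)C(C)C | starting material
10 | dilithium dianion of 5-methylhexane-2,4-dione (C1 and C3 deprotonated) | [Li+].[Li+].[CH2-]C(=O)[CH-]C(=O)C(C)C | intermediate (not isolated)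
11 | 2,2-diphenylethyl (2S)-2,8-dimethyl-2-(3-methylbut-2-en-1-yl)-3,5,7-trioxononanoate | CC(C)C(=O)CC(=O)CC(=O)[C@](C)(CC=C(C)C)C(=O)OCC(c1ccccc1)c1ccccc1 | intermediate (not isolated)
12 | (6S)-3,5-dihydroxy-6-methyl-6-(3-methylbut-2-en-1-yl)-2-(2-methylpropanoyl)cyclohexa-2,4-dien-1-one (enol form of the 2-isobutyryl-4-methyl-4-prenyl trione) | OC1=CC(O)=C(C(=O)C(C)C)C(=O)[C@@]1(C)CC=C(C)C | intermediate
13 | nerol, (2Z)-3,7-dimethylocta-2,6-dien-1-ol | CC(C)=CCC/C(C)=C\CO | starting material
14 | [(2R,3S)-3-methyl-3-(4-methylpent-3-en-1-yl)oxiran-2-yl]methanol | CC(C)=CCC[C@]1(C)O[C@@H]1CO | intermediate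
15 | (2S,3S)-3-methyl-3-(4-methylpent-3-en-1-yl)oxirane-2-carbaldehyde | CC(C)=CCC[C@]1(C)O[C@@H]1C=O | intermediate
16 | Knoevenagel alkylidene of 12 and 15 (exocyclic C3=C7, epoxide intact, alkene geometry open) | CC(C)=CCC[C@]1(C)O[C@@H]1C=C1C(=O)C(C(=O)C(C)C)=C(O)[C@@](C)(CC=C(C)C)C1=O | intermediate (not isolated)
17 | (6S)-3,5-dihydroxy-6-methyl-6-(3-methylbut-2-en-1-yl)-4-{[(2R,3S)-3-methyl-3-(4-methylpent-3-en-1-yl)oxiran-2-yl]methyl}-2-(2-methylpropanoyl)cyclohexa-2,4-dien-1-one | CC(C)=CCC[C@]1(C)O[C@@H]1CC1=C(O)[C@](C)(CC=C(C)C)C(=O)C(C(=O)C(C)C)=C1O | intermediate (not isolated)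
18 | (2S,7S)-4-hydroxy-2-[(2S)-2-hydroxy-6-methylhept-5-en-2-yl]-7-methyl-7-(3-methylbut-2-en-1-yl)-5-(2-methylpropanoyl)-2,3-dihydro-1-benzofuran-6(7H)-one (chelated enol; the target without its C1 prenyl group) | CC(C)=CCC[C@](C)(O)[C@@H]1CC2=C(O1)[C@](C)(CC=C(C)C)C(=O)C(C(=O)C(C)C)=C2O | intermediate
19 | 3-methylbut-2-en-1-ol (prenol) | CC(C)=CCO | starting material
20 | tert-butyl 3-methylbut-2-en-1-yl carbonate | CC(C)=CCOC(=O)OC(C)(C)C | intermediate
21 | (2S,5R,7S)-2-[(2S)-2-hydroxy-6-methylhept-5-en-2-yl]-7-methyl-5,7-bis(3-methylbut-2-en-1-yl)-5-(2-methylpropanoyl)-2,3-dihydro-1-benzofuran-4,6(5H,7H)-dione | CC(C)=CCC[C@](C)(O)[C@@H]1CC2=C(O1)[C@](C)(CC=C(C)C)C(=O)[C@](CC=C(C)C)(C(=O)C(C)C)C2=O | target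

## Step count and least certain steps

Total: 11 steps. Longest linear sequence: 8 steps (steps 1–6, 9 and 11); steps 7–8 and step 10 are side branches.

**Step 6 (key step).** The ester sits on a neopentyl-type carbon, so ring closure may stall at the open-chain stage or divert to O-acylation through the C2 enolate oxygen. Proton transfer to the dianion from residual imidazole would also erode the first acylation. The fallback sets out from 7 and 9 and rejoins at 12, replacing the dianion by a masked one and separating the two bond formations. Acid 7 is converted with 1-chloro-N,N,2-trimethylprop-1-en-1-amine into 2,2-diphenylethyl (2R)-2-(chlorocarbonyl)-2,5-dimethylhex-4-enoate F1. Diketone 9 is silylated via 5-methyl-4-(trimethylsilyloxy)hex-3-en-2-one F2 to 5-methyl-2,4-bis(trimethylsilyloxy)hexa-1,3-diene F3. F1 and F3 are joined in a Mukaiyama-type terminal C-acylation (Me3SiOTf cat., CH2Cl2, −78 °C to rt) to give, after hydrolytic work-up, the triketo ester 11, now isolated. 11 is closed to 12 with NaH in THF.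

**Step 9.** The epoxide may be opened too early, either in the aldehyde under amine catalysis or at the alkylidene stage by a ring oxygen, which would end in aromatisation to a furan and loss of C8. In the closure, attack at the tertiary carbon (six-membered ether) or through O2 may compete. The fallback sets out from 12, with geraniol as an extra commercial starting material, and rejoins at 18. It replaces the epoxide by a protected diol and the epoxide opening by a Mitsunobu etherification.
- Geraniol is epoxidised (Ti(OiPr)4, D-(−)-diethyl tartrate, t-BuOOH) to [(2R,3R)-3-methyl-3-(4-methylpent-3-en-1-yl)oxiran-2-yl]methanol F4.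
- Acetone with catalytic BF3·OEt2 adds with inversion at the tertiary carbon to give [(4R,5S)-2,2,5-trimethyl-5-(4-methylpent-3-en-1-yl)-1,3-dioxolan-4-yl]methanol F5.
- TEMPO/PhI(OAc)2 oxidation gives (4S,5S)-2,2,5-trimethyl-5-(4-methylpent-3-en-1-yl)-1,3-dioxolane-4-carbaldehyde F6, an aldehyde of the α,β-dioxygenated type that has no electrophile next to the alkylidene.
- The same reductive alkylation of 12 gives the C3-alkylated acetonide F7.
- Aqueous acetic acid releases the diol, (6S)-4-[(2R,3S)-2,3-dihydroxy-3,7-dimethyloct-6-en-1-yl]-3,5-dihydroxy-6-methyl-6-(3-methylbut-2-en-1-yl)-2-(2-methylpropanoyl)cyclohexa-2,4-dien-1-one F8.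
- PPh3 and diisopropyl azodicarboxylate activate only the secondary C8 hydroxyl, which the acidic C4 enol displaces with inversion to give 18. The tertiary C9 hydroxyl cannot be activated, so the six-membered ether is excluded.

**Step 11.** Facial discrimination at C1 may be poor, since C5 offers only methyl against prenyl. Attack through oxygen or at the substituted allyl terminus, and retro-Claisen loss of an acyl group from the crowded product, are further risks. The fallback sets out from 18 and rejoins at 21, separating stereocontrol from prenyl regiochemistry. Allylation of 18 with allyl tert-butyl carbonate under the same palladium–ligand system (ligand enantiomer chosen for F9), where ligand control of a prochiral enolate is best established and no branched isomer can arise, gives the C1-allyl compound F9. Cross-metathesis of F9 with 2-methylbut-2-ene (second-generation Grubbs catalyst, CH2Cl2, 40 °C) then converts allyl into prenyl; the existing prenyl-type alkenes only undergo degenerate exchange.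

## Further compounds

F1 | step 6 | 2,2-diphenylethyl (2R)-2-(chlorocarbonyl)-2,5-dimethylhex-4-enoate | ClC(=O)[C@](C)(CC=C(C)C)C(=O)OCC(c1ccccc1)c1ccccc1
F2 | step 6 | 5-methyl-4-(trimethylsilyloxy)hex-3-en-2-one (isomer mixture) | CC(=O)C=C(O[Si](C)(C)C)C(C)C
F3 | step 6 | 5-methyl-2,4-bis(trimethylsilyloxy)hexa-1,3-diene | C=C(O[Si](C)(C)C)C=C(O[Si](C)(C)C)C(C)C
F4 | step 9 | [(2R,3R)-3-methyl-3-(4-methylpent-3-en-1-yl)oxiran-2-yl]methanol | CC(C)=CCC[C@@]1(C)O[C@@H]1CO
F5 | step 9 | [(4R,5S)-2,2,5-trimethyl-5-(4-methylpent-3-en-1-yl)-1,3-dioxolan-4-yl]methanol | CC(C)=CCC[C@]1(C)OC(C)(C)O[C@@H]1CO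
F6 | step 9 | (4S,5S)-2,2,5-trimethyl-5-(4-methylpent-3-en-1-yl)-1,3-dioxolane-4-carbaldehyde | CC(C)=CCC[C@]1(C)OC(C)(C)O[C@@H]1C=O
F7 | step 9 | (6S)-3,5-dihydroxy-6-methyl-6-(3-methylbut-2-en-1-yl)-2-(2-methylpropanoyl)-4-{[(4R,5S)-2,2,5-trimethyl-5-(4-methylpent-3-en-1-yl)-1,3-dioxolan-4-yl]methyl}cyclohexa-2,4-dien-1-one | CC(C)=CCC[C@]1(C)OC(C)(C)O[C@@H]1CC1=C(O)[C@](C)(CC=C(C)C)C(=O)C(C(=O)C(C)C)=C1O
F8 | step 9 | (6S)-4-[(2R,3S)-2,3-dihydroxy-3,7-dimethyloct-6-en-1-yl]-3,5-dihydroxy-6-methyl-6-(3-methylbut-2-en-1-yl)-2-(2-methylpropanoyl)cyclohexa-2,4-dien-1-one | CC(C)=CCC[C@](C)(O)[C@H](O)CC1=C(O)[C@](C)(CC=C(C)C)C(=O)C(C(=O)C(C)C)=C1O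
F9 | step 11 | (2S,5R,7S)-2-[(2S)-2-hydroxy-6-methylhept-5-en-2-yl]-7-methyl-7-(3-methylbut-2-en-1-yl)-5-(2-methylpropanoyl)-5-(prop-2-en-1-yl)-2,3-dihydro-1-benzofuran-4,6(5H,7H)-dione | CC(C)=CCC[C@](C)(O)[C@@H]1CC2=C(O1)[C@](C)(CC=C(C)C)C(=O)[C@](CC=C)(C(=O)C(C)C)C2=O
A1 | alternative 1 | 4,6-bis(methoxymethoxy)-7-methyl-2-(prop-1-en-2-yl)-2,3-dihydro-1-benzofuran, C8 set | CC(=C)[C@@H]1Cc2c(O1)c(C)c(OCOC)cc2OCOC
A2 | alternative 2 | (2S,7S)-7-methyl-7-(3-methylbut-2-en-1-yl)-2-[(2S)-6-methyl-2-(triethylsilyloxy)hept-5-en-2-yl]-2,3-dihydro-1-benzofuran-4,6(5H,7H)-dione | CC(C)=CCC[C@](C)(O[Si](CC)(CC)CC)[C@@H]1CC2=C(O1)[C@](C)(CC=C(C)C)C(=O)CC2=O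
A3 | alternative 3 | (2S)-4,6-bis(tert-butyldimethylsilyloxy)-7-methyl-2-[(2S)-6-methyl-2-(triethylsilyloxy)hept-5-en-2-yl]-2,3-dihydro-1-benzofuran | CC(C)=CCC[C@](C)(O[Si](CC)(CC)CC)[C@@H]1Cc2c(O1)c(C)c(O[Si](C)(C)C(C)(C)C)cc2O[Si](C)(C)C(C)(C)C
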